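**Strategy.** The route rests on treating the middle phenol ring of the three-ring C-6 side chain (ring G: C–OH, ortho C–CH2Ar, para C–CH2Ar') as the aromatic tautomer of a 6-arylidenecyclohex-2-enone. Its ArCH2–C(ortho) bond is made by acid-mediated aldol condensation between a formyl group on the fully elaborated (S)-flavanone fragment and racemic 4-[2-(benzyloxy)benzyl]cyclohex-2-enone. Dehydration and isoaromatization in the same flask create the phenol. Either α-carbon of the enone becomes an equivalent ortho carbon, so the ortho/para and ring-choice problems of a Friedel–Crafts benzylation cannot arise. The C-2 stereocentre comes from (S)-pinocembrin, and one hydrogenolysis finishes the synthesis.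

Key step: step 7

Assumption: (S)-pinocembrin, 2,2-dimethyl-4H-1,3-benzodioxine-6-carbaldehyde, cyclohex-2-en-1-one, 3-ethoxycyclohex-2-en-1-one and 1-(benzyloxy)-2-(bromomethyl)benzene are taken as purchasable; the cyclohexene intermediates are used racemic because their stereocentre disappears on aromatization.

Step 1
Reactants: 1 (S)-pinocembrin
Product: 2 (2S)-5-hydroxy-2-phenyl-7-[(triisopropylsilyl)oxy]chroman-4-one
Conditions: TIPSCl, imidazole, DMF, 0 °C
Reagents that add atoms: chlorotriisopropylsilane (TIPSCl), CC(C)[Si](Cl)(C(C)C)C(C)C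
Why: Silyl ether formation on the more acidic, non-chelated 7-OH while the 5-OH stays hydrogen-bonded to the C-4 carbonyl; imidazole is too weak a base to open the flavanone, so the C-2 stereocentre brought in with 1 is retained.

Step 2
Reactants: 2 (2S)-5-hydroxy-2-phenyl-7-[(triisopropylsilyl)oxy]chroman-4-one; 3 2,2-dimethyl-4H-1,3-benzodioxine-6-carbaldehyde
Product: 5 (2S)-6-(5-formyl-2-hydroxybenzyl)-5,7-dihydroxy-2-phenylchroman-4-one, via silyl ether 4 (not isolated)
Conditions: ZnCl2, dioxane, 80 °C; then 48% aq. HF, MeCN, 25 °C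
Reagents that add atoms: none
Why: Zinc-mediated ortho-quinone methide Friedel–Crafts alkylation in which ZnCl2 opens the acetonide of 3 with loss of acetone and the zinc-bound 5-OH, the only free phenol of 2, should deliver the quinone methide to its ortho carbon C-6 (electrophiles generally enter ortho to the free chelated 5-OH of 5-hydroxy-7-alkoxyflavonoids), after which HF cleaves the aryl silyl ether without touching aldehyde or flavanone.

Step 3
Reactants: 3 2,2-dimethyl-4H-1,3-benzodioxine-6-carbaldehyde; 6 cyclohex-2-en-1-one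
Product: 8 2-[(2,2-dimethyl-4H-1,3-benzodioxin-6-yl)methyl]phenol, via arylidene dienone 7 (not isolated)
Conditions: KOH, EtOH, 25 → 78 °C; then AcOH to pH 7
Reagents that add atoms: none
Why: Claisen–Schmidt aldol condensation at the α'-carbon of the enone (the site used by 4,4-disubstituted cyclohexenones) followed by base-mediated isoaromatization of the cross-conjugated dienone to the phenoxide, which makes the sequence irreversible and leaves the base-stable acetonide intact.

Step 4
Reactants: 5 (2S)-6-(5-formyl-2-hydroxybenzyl)-5,7-dihydroxy-2-phenylchroman-4-one; 8 2-[(2,2-dimethyl-4H-1,3-benzodioxin-6-yl)methyl]phenol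
Product: 9 (2S)-6-(5-formyl-2-hydroxybenzyl)-5,7-dihydroxy-8-[2-hydroxy-5-(2-hydroxybenzyl)benzyl]-2-phenylchroman-4-one
Conditions: ZnCl2, dioxane, 80 °C
Reagents that add atoms: none
Why: Zinc-mediated ortho-quinone methide Friedel–Crafts alkylation at C-8, the only free position of the phloroglucinol ring of 5 and ortho to its free 7-OH, with the formyl-bearing phenol ring deactivated and the acylphloroglucinol ring expected to outcompete the simple phenol ring of 8.

Step 5
Reactants: 10 3-ethoxycyclohex-2-en-1-one; 11 1-(benzyloxy)-2-(bromomethyl)benzene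
Product: 12 rac-6-[2-(benzyloxy)benzyl]-3-ethoxycyclohex-2-en-1-one
Conditions: LiN(iPr)2, THF, −78 °C; then 11, −78 → 0 °C
Reagents that add atoms: none
Why: Stork–Danheiser alkylation, in which kinetic deprotonation of the vinylogous ester at its α'-carbon is followed by SN2 reaction with the benzylic bromide.

Step 6
Reactants: 12 rac-6-[2-(benzyloxy)benzyl]-3-ethoxycyclohex-2-en-1-one
Product: 14 rac-4-[2-(benzyloxy)benzyl]cyclohex-2-en-1-one, via allylic alcohol 13 (not isolated)
Conditions: LiAlH4, Et2O, 0 °C; then 1 M aq. HCl, 25 °C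
Reagents that add atoms: water, O
Why: Stork–Danheiser enone transposition, in which 1,2-reduction gives the allylic alcohol and aqueous acid ionizes it to the ethoxy-stabilized allyl cation that water captures at the former C-3, releasing ethanol and the 4-substituted enone while the benzyl ether is inert.

Step 7
Reactants: 9 (2S)-6-(5-formyl-2-hydroxybenzyl)-5,7-dihydroxy-8-[2-hydroxy-5-(2-hydroxybenzyl)benzyl]-2-phenylchroman-4-one; 14 rac-4-[2-(benzyloxy)benzyl]cyclohex-2-en-1-one
Product: 17 (2S)-6-(5-{5-[2-(benzyloxy)benzyl]-2-hydroxybenzyl}-2-hydroxybenzyl)-5,7-dihydroxy-8-[2-hydroxy-5-(2-hydroxybenzyl)benzyl]-2-phenylchroman-4-one, via aldol adduct 15 (not isolated), via arylidene dienone 16 (not isolated)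
Conditions: 14 (3 equiv), HCl (4 M in dioxane), AcOH, 25 → 50 °C
Reagents that add atoms: none
Why: Acid-mediated Claisen–Schmidt aldol condensation and isoaromatization: the dienol of 14 adds through its α'-carbon to the protonated formyl group of 9 and forms the ArCH–C bond, the para-hydroxybenzylic alcohol of 15 ionizes and loses the α-proton to give dienone 16, and enolization through C-4 of the enone ring, protonation of the exocyclic carbon and loss of a C-5 proton turn that ring into the phenol. The closest known reactions are the HCl/AcOH condensation of 4-hydroxybenzaldehydes with cyclohexanones and the acid-induced isoaromatization of arylidenecyclohexanones to benzylphenols. No ring is closed and no stereocentre is created: the racemic centre of 14 and the alkene geometry of 16 vanish on aromatization, and the (S)-C-2 centre is untouched because the chelated flavanone should not open in acid at this temperature. Regioselectivity is secured by the substrate, since C-2 and C-6 of a 4-substituted cyclohexenone both become an ortho carbon of the same para-substituted phenol, and a γ-adduct at the substituted C-4 cannot dehydrate and reverts. Chemoselectivity rests on the aldehyde being the only unhindered carbonyl electrophile (the flavanone C-4 ketone is a chelated vinylogous ester), on the excess of 14, and on aromatization as the thermodynamic sink.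

Step 8
Reactants: 17 (2S)-6-(5-{5-[2-(benzyloxy)benzyl]-2-hydroxybenzyl}-2-hydroxybenzyl)-5,7-dihydroxy-8-[2-hydroxy-5-(2-hydroxybenzyl)benzyl]-2-phenylchroman-4-one
Product: 18 sarmentosumin D
Conditions: H2 (1 atm), 10% Pd/C, EtOAc/MeOH, 25 °C
Reagents that add atoms: none
Why: Hydrogenolysis of the single aryl benzyl ether over palladium on carbon, under which the flavanone carbonyl, its benzylic C-2–O bond and the diarylmethane links should survive.

**Compound list**

1 | (S)-pinocembrin, (2S)-5,7-dihydroxy-2-phenylchroman-4-one | O=C1C[C@@H](c2ccccc2)Oc2cc(O)cc(O)c21 | starting material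
2 | (2S)-5-hydroxy-2-phenyl-7-[(triisopropylsilyl)oxy]chroman-4-one | O=C1C[C@@H](c2ccccc2)Oc2cc(O[Si](C(C)C)(C(C)C)C(C)C)cc(O)c21 | intermediate
3 | 2,2-dimethyl-4H-1,3-benzodioxine-6-carbaldehyde | CC1(C)OCc2cc(C=O)ccc2O1 | starting material
4 | (2S)-6-(5-formyl-2-hydroxybenzyl)-5-hydroxy-2-phenyl-7-[(triisopropylsilyl)oxy]chroman-4-one (not isolated) | O=C1C[C@@H](c2ccccc2)Oc2cc(O[Si](C(C)C)(C(C)C)C(C)C)c(Cc3cc(C=O)ccc3O)c(O)c21 | intermediate
5 | (2S)-6-(5-formyl-2-hydroxybenzyl)-5,7-dihydroxy-2-phenylchroman-4-one | O=C1C[C@@H](c2ccccc2)Oc2cc(O)c(Cc3cc(C=O)ccc3O)c(O)c21 | intermediate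
6 | cyclohex-2-en-1-one | O=C1C=CCCC1 | starting material
7 | (6E)-6-[(2,2-dimethyl-4H-1,3-benzodioxin-6-yl)methylidene]cyclohex-2-en-1-one (not isolated) | CC1(C)OCc2cc(/C=C3/C(=O)C=CCC3)ccc2O1 | intermediate
8 | 2-[(2,2-dimethyl-4H-1,3-benzodioxin-6-yl)methyl]phenol | CC1(C)OCc2cc(Cc3ccccc3O)ccc2O1 | intermediate
9 | (2S)-6-(5-formyl-2-hydroxybenzyl)-5,7-dihydroxy-8-[2-hydroxy-5-(2-hydroxybenzyl)benzyl]-2-phenylchroman-4-one | O=C1C[C@@H](c2ccccc2)Oc2c(Cc3cc(Cc4ccccc4O)ccc3O)c(O)c(Cc3cc(C=O)ccc3O)c(O)c21 | intermediate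
10 | 3-ethoxycyclohex-2-en-1-one | CCOC1=CC(=O)CCC1 | starting material
11 | 1-(benzyloxy)-2-(bromomethyl)benzene | BrCc1ccccc1OCc1ccccc1 | starting material
12 | rac-6-[2-(benzyloxy)benzyl]-3-ethoxycyclohex-2-en-1-one | CCOC1=CC(=O)C(Cc2ccccc2OCc2ccccc2)CC1 | intermediate
13 | 6-[2-(benzyloxy)benzyl]-3-ethoxycyclohex-2-en-1-ol, racemic diastereomer mixture (not isolated) | CCOC1=CC(O)C(Cc2ccccc2OCc2ccccc2)CC1 | intermediate
14 | rac-4-[2-(benzyloxy)benzyl]cyclohex-2-en-1-one | O=C1C=CC(Cc2ccccc2OCc2ccccc2)CC1 | intermediate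
15 | aldol adduct: 9 with its formyl group converted to CH(OH) bonded to C-6 of 4-[2-(benzyloxy)benzyl]cyclohex-2-en-1-one, diastereomer mixture at the three new centres, (2S) at the flavanone (not isolated) | O=C1C[C@@H](c2ccccc2)Oc2c(Cc3cc(Cc4ccccc4O)ccc3O)c(O)c(Cc3cc(C(O)C4CC(Cc5ccccc5OCc5ccccc5)C=CC4=O)ccc3O)c(O)c21 | intermediate
16 | arylidene dienone: (6E)-6-arylidene-4-[2-(benzyloxy)benzyl]cyclohex-2-en-1-one in which the arylidene carbon is the former formyl carbon of 9, epimer mixture at the ring carbon, (2S) at the flavanone (not isolated) | O=C1C[C@@H](c2ccccc2)Oc2c(Cc3cc(Cc4ccccc4O)ccc3O)c(O)c(Cc3cc(/C=C4/C(=O)C=CC(Cc5ccccc5OCc5ccccc5)C4)ccc3O)c(O)c21 | intermediate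
17 | (2S)-6-(5-{5-[2-(benzyloxy)benzyl]-2-hydroxybenzyl}-2-hydroxybenzyl)-5,7-dihydroxy-8-[2-hydroxy-5-(2-hydroxybenzyl)benzyl]-2-phenylchroman-4-one (terminal O-benzyl ether of the target) | O=C1C[C@@H](c2ccccc2)Oc2c(Cc3cc(Cc4ccccc4O)ccc3O)c(O)c(Cc3cc(Cc4cc(Cc5ccccc5OCc5ccccc5)ccc4O)ccc3O)c(O)c21 | intermediate
18 | sarmentosumin D, (2S)-5,7-dihydroxy-6-(2-hydroxy-5-{2-hydroxy-5-[(2-hydroxyphenyl)methyl]benzyl}benzyl)-8-[2-hydroxy-5-(2-hydroxybenzyl)benzyl]-2-phenylchroman-4-one | O=C1C[C@@H](c2ccccc2)Oc2c(Cc3cc(Cc4ccccc4O)ccc3O)c(O)c(Cc3cc(Cc4cc(Cc5ccccc5O)ccc4O)ccc3O)c(O)c21 | target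

**Totals.** Total step count: 8. Longest linear sequence: 5 steps (steps 1, 2, 4, 7, 8).

**Steps most likely to fail**

1. The key condensation (step 7). Intermolecular capture of the para-hydroxybenzylic cation by free phenol rings, self-condensation of the enone, or condensation at C-3 of the flavanone may outpace dehydration, and isoaromatization may stall at the dienone. The fallback sets out from 9 and 14 and comes back at 17. The formyl group of 9 is reduced chemoselectively (NaBH4, EtOH/THF, −20 °C; the chelated flavanone ketone reacts far more slowly) to the benzylic alcohol F1. Enone 14 is aromatized by aerobic dehydrogenation (Pd(O2CCF3)2, 2-(dimethylamino)pyridine, TsOH, O2, DMSO, 80 °C) to 4-[2-(benzyloxy)benzyl]phenol F2. A ZnCl2-mediated para-quinone methide Friedel–Crafts alkylation of excess F2 with F1 in dioxane then places the benzyl group ortho to the free OH of F2 (its para position is blocked and the benzyloxy ring is less activated) and gives 17.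

2. The directed alkylation (step 2). Site selectivity between C-6 and C-8 may be poor, or the silyl ether may be lost before the alkylation so that the directing effect disappears. The fallback sets out from 1 and comes back at 5. Unprotected 1 is coupled directly with one equivalent of 3 (ZnCl2, dioxane, 80 °C), and the C-6 mono-adduct 5 is separated by chromatography from the C-8 isomer and the bis-adduct; the assignment would rest on the HMBC correlation of the chelated 5-OH with C-6. No compound outside the list is made on the way (F0).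

3. The C-8 alkylation (step 4). The quinone methide from 8 may alkylate the free phenol ring of another molecule of 8 (oligomerization) faster than it attacks C-8. The fallback sets out from 8 and 5 and comes back at 18. The phenol of 8 is capped (benzyl bromide, K2CO3, acetone, 25 °C) to give 6-[2-(benzyloxy)benzyl]-2,2-dimethyl-4H-1,3-benzodioxine F3. F3 is coupled with 5 as in step 4 to the O-benzyl aldehyde F4, which is condensed with 14 as in step 7 to the bis-benzyl ether F5. The hydrogenolysis of step 8 then removes both benzyl groups and gives 18.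

**Further compounds**

F1 | step 7 | (2S)-5,7-dihydroxy-6-[2-hydroxy-5-(hydroxymethyl)benzyl]-8-[2-hydroxy-5-(2-hydroxybenzyl)benzyl]-2-phenylchroman-4-one | O=C1C[C@@H](c2ccccc2)Oc2c(Cc3cc(Cc4ccccc4O)ccc3O)c(O)c(Cc3cc(CO)ccc3O)c(O)c21
F2 | step 7 | 4-[2-(benzyloxy)benzyl]phenol | Oc1ccc(Cc2ccccc2OCc2ccccc2)cc1
F0 | step 2 | none | none
F3 | step 4 | 6-[2-(benzyloxy)benzyl]-2,2-dimethyl-4H-1,3-benzodioxine | CC1(C)OCc2cc(Cc3ccccc3OCc3ccccc3)ccc2O1
F4 | step 4 | (2S)-8-{5-[2-(benzyloxy)benzyl]-2-hydroxybenzyl}-6-(5-formyl-2-hydroxybenzyl)-5,7-dihydroxy-2-phenylchroman-4-one | O=C1C[C@@H](c2ccccc2)Oc2c(Cc3cc(Cc4ccccc4OCc4ccccc4)ccc3O)c(O)c(Cc3cc(C=O)ccc3O)c(O)c21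
F5 | step 4 | (2S)-8-{5-[2-(benzyloxy)benzyl]-2-hydroxybenzyl}-6-(5-{5-[2-(benzyloxy)benzyl]-2-hydroxybenzyl}-2-hydroxybenzyl)-5,7-dihydroxy-2-phenylchroman-4-one | O=C1C[C@@H](c2ccccc2)Oc2c(Cc3cc(Cc4ccccc4OCc4ccccc4)ccc3O)c(O)c(Cc3cc(Cc4cc(Cc5ccccc5OCc5ccccc5)ccc4O)ccc3O)c(O)c21
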